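The vessel is a stirred flask at constant temperature: substrate runs in at a steady rate into a little free catalyst, and target, isomer of the product and over-reaction product appear.

| flask | substrate | free catalyst | temperature | remark | time |
|---|---|---|---|---|---|
| Wednesday's | 0.050 M (fed, over 8.0 min) | 0.5 mol% | 32 °C | run made earlier |  |
| Sunday's | 0.075 M (fed, over 8.0 min) | 0.5 mol% | 49 °C | run made earlier |  |
| epsilon | 0.10 M (fed, over 8.0 min) | 0.5 mol% | 35 °C |  | 20 min |
| delta | 0.10 M (fed, over 8.0 min) | 0.5 mol% | 45 °C |  | 20 min |

| run | time / min | isomer of the product / % | substrate / % | over-reaction product / % | target / % | catalyst intermediate A / % |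
|---|---|---|---|---|---|---|
| Wednesday's | 1.50 | 0.8 | 14.1 | 0.2 | 4.1 | 0.1 |
| Wednesday's | 2.50 | 0 | 21.5 | 0 | 7.9 | 0.1 |
| Wednesday's | 4.00 | 2.1 | 35.6 | 0.9 | 11.9 | 0.1 |
| Wednesday's | 6.00 | 1.2 | 50.7 | 1.1 | 18.3 | 1.4 |
| Wednesday's | 8.00 | 5.9 | 66.7 | 3.2 | 22.4 | 2.4 |
| Wednesday's | 12.0 | 9.7 | 48.8 | 7.5 | 32.3 | 0 |
| Wednesday's | 20.0 | 17.1 | 18.8 | 17.8 | 46.9 | 0 |
| Sunday's | 1.50 | 5.1 | 2.4 | 1.2 | 11.8 | 0.4 |
| Sunday's | 3.00 | 9.7 | 4.1 | 5.6 | 20.5 | 2.5 |
| Sunday's | 4.00 | 8.6 | 4.0 | 10.9 | 26.6 | 2.6 |
| Sunday's | 6.00 | 14.4 | 1.7 | 22.3 | 35.2 | 0 |
| Sunday's | 8.00 | 17.3 | 2.0 | 37.5 | 42.8 | 1.5 |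
| Sunday's | 10.0 | 16.4 | 0 | 47.7 | 32.2 | 0 |

(readings scatter by 1 percentage point)

- percentages count the whole charge, also what has not yet gone in

* which of these there is most of at the end, counted by the substrate in it, epsilon (isomer of the product / substrate / target / over-reaction product / catalyst intermediate A)
* which of these there is most of at the end, counted by the substrate in it, delta (isomer of the product / substrate / target / over-reaction product / catalyst intermediate A)
* final amount of the leader among these, as a percentage of the substrate charged, in epsilon
* final amount of the leader among these, as a percentage of the substrate charged, in delta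

**What sets the speed at which substrate disappears?** Not the substrate. After the feed in Wednesday's run, a first-order reading gives 0.0781 min⁻¹ at first and then 0.119 min⁻¹, so the constant grows as substrate falls. A straight line will do instead, with a fall, as a fraction of the charge, of 0.0399 min⁻¹. That is zero order in substrate, and the concentration to watch is the catalyst's.

**What do you carry to a new flask?** The turnover speed N, the substrate one catalyst handles per minute: here 7.98 min⁻¹. At one temperature, N times the loading gives the fraction of the charge used per minute, whatever the molarity, while the line stays straight.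

**But that is at 32 °C. What about temperature?** In Sunday's run the substrate readings stay at or below 4.1% during the feed, so consumption about matches the feed, and N there is about 25.0 min⁻¹ or more. Interpolating logarithmically gives estimates of 9.76 min⁻¹ for epsilon and 19.1 min⁻¹ for delta. By this estimate substrate lasts about 20.5 min in epsilon and 10.5 min in delta.

**What does that buy?** The age of the target. Made steadily over that span, it has a mean age a of 9.76 min in epsilon and 14.8 min in delta. Over-reaction product grows per unit of target at 0.0325 min⁻¹ late in Wednesday's run and 0.192 min⁻¹ in Sunday's. Interpolated, k is 0.0445 min⁻¹ for epsilon and 0.126 min⁻¹ for delta. In the last reading of Wednesday's run target is a share s = 0.733 of target plus isomer of the product; I hold s fixed, so that pool keeps exp(−s·k·a). My reckoning for epsilon is target 53.3% against over-reaction product 27.2%, so target leads. For delta it is over-reaction product 74.5% against target 18.7%, so over-reaction product leads.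

The forecast names target at 44% for epsilon, below my figure, and over-reaction product at 75% for delta, adding “Target probably leads, though not securely”.

The simulation gives target at 48.5% in epsilon and over-reaction product at 72.4% in delta.

    substrate + free catalyst → catalyst intermediate A (k = 21000 M⁻¹ min⁻¹, Ea = 37.0 kJ mol⁻¹)
    catalyst intermediate B → free catalyst + target (k = 39.0 min⁻¹, Ea = 76.0 kJ mol⁻¹)
    target → over-reaction product (k = 0.0440 min⁻¹, Ea = 84.0 kJ mol⁻¹)
    target ⇌ isomer of the product (K = 0.480, k = 0.120 min⁻¹, Ea = 91.0 kJ mol⁻¹, ΔH = −2.00 kJ mol⁻¹)
    catalyst intermediate A ⇌ catalyst intermediate B (K = 0.550, k = 68.0 min⁻¹, Ea = 71.0 kJ mol⁻¹, ΔH = 3.00 kJ mol⁻¹)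
    (constants at 35 °C)

In epsilon, substrate falls from 55.6% to 44.3% between 8.00 min and 10.0 min, an N of 11.4 min⁻¹, above my estimate. A neighbour flask is like epsilon but holds 2 mol% of free catalyst; there the estimated N gives a consumption, as a fraction of the charge, of 0.195 min⁻¹, faster than the feed's 0.125 min⁻¹, so I take a as 16.0 min. That predicts target 43.5%, and the neighbour flask holds 39.7%. Epsilon has not come to rest at 20 min: substrate stands at 0%, but target still holds 48.5%. In epsilon at 50.0 min target is 19.5%, and at 200 min it is 0.270%, with over-reaction product at 99.6%.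

All runs were generated by integration with made-up constants; the scatter is artificial.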